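## Structural features

Dihydroptychantol A (17) is a macrocyclic bis(bibenzyl). Four benzene rings are joined into one 18-membered ring by two CH2CH2 bridges and two diaryl ether oxygens (two ring atoms of ring A, three of ring B, four of ring C, three of ring D, four bridge carbons, two oxygens). Ring A carries its ether oxygen (to ring D) ortho to bridge 1 and a free OH para to that oxygen. Ring B carries bridge 1 para to its free OH and its ether oxygen (to ring C) ortho to the OH. Ring C is para-linked between the ring B oxygen and bridge 2, and ring D is meta-linked between bridge 2 and the ring A oxygen. There is no stereocenter and no double bond, so no configuration has to be set. The fragile groups are the two electron-rich phenols, above all ring B, which is a catechol monoaryl ether and easily oxidised; the ethers and bridges are robust. The difficulty is threefold: two unsymmetrical diaryl ethers (one at a ring A carbon flanked by bridge 1), closure of an 18-membered ring against chain growth, and pairing each oxygen with the right ring. The key step uses the positions of the two hydroxyl carbons, para to the ether carbon on ring A and ortho to it on ring B, which are the positions from which a nitro group activates a halogen-bearing carbon toward a phenoxide, so the activating groups later become the hydroxyls; it also uses the fact that rings C and D without the ethers are a plain 3,4'-dihydroxybibenzyl whose phenols can be told apart by one silyl group.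

## Logic of the disconnections

**17 back to 15 (through 16).** The two phenolic C–O bonds, on ring A para to the ether carbon and on ring B ortho to it, are exchanged for C–N bonds. The reason is that nitrogen has to sit on these carbons anyway, and leaving the hydroxyls to the end keeps the oxidation-prone phenols away from base, heat and reductant. The gain is in handling, not in skeleton. The demand is that both amino groups are diazotised fully in a medium that dissolves the lipophilic macrocycle, and that 16 is consumed in solution, unheated and never isolated, with the ring B aryl radical captured by copper before it can attack ring C.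

**15 back to 14.** Only N–H bonds are exchanged for N–O bonds. The reason is that nitro groups are what the ring-forming step needs. The gain is a neutral, air-stable, base-stable macrocycle. The demand is a reduction that touches nothing else, which is mild because 14 holds no halogen, alkene or benzyl group.

**14 back to 5 and 11 (through 13 and 12).** Two bonds are cut: the bond from the ring A carbon (para to nitro, next to bridge 1) to the ring D oxygen, and the bond from the ring B carbon (ortho to nitro) to the ring C oxygen. Both carbons are nitro-activated, and cutting both removes the macrocycle and both ethers at once and leaves two bibenzyls of similar size, each with one bridge in place. The demand is pairing and order. The halogen pattern of 5 was tested against two variants and kept: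
- A difluoride would offer the first phenoxide two carbons of similar reactivity and lose the pairing.
- Swapping the halogens would narrow the reactivity gap without making the ring closure easier.

So the better leaving group stays on the unhindered ring B carbon and the poorer one on the hindered ring A carbon. The silyl group of 11 stays the bulkiest common one, so that it outlasts the base and the fluoride ion released in the first substitution. The second substitution needs heat and high dilution.

**5 back to 4.** The central single bond of bridge 1 is seen as a C=C bond. This allows the bridge to be made by olefination. The demand is a reductant that saturates a stilbene but leaves two nitro groups and the C–Cl bond alone and brings no nucleophile to the C–F carbon.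

**4 back to 2 and 3.** The C=C bond of bridge 1 is cut. The ylide carbon is placed on the ring B side because there it is para to nitro and forms with a weak base. The gain is two one-ring pieces. The demand is a base that is weak and non-nucleophilic, because the fluoride of 2 and the chloride of 3 (ortho to CHO, para to NO2) are both open to substitution.

**2 back to 1.** The C–P bond is cut, giving a benzylic bromide that is bought. The demand is only a temperature low enough that the phosphine attacks the benzylic carbon alone.

**11 back to 10.** The C=C bond of bridge 2 and the O–benzyl bond are restored. The two phenols are differentiated from the start, one as a benzyl ether and one as a silyl ether, and a single hydrogenation both builds the bridge and frees the ring C phenol alone. The demand is that the aryl silyl ether survives hydrogenation.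

**10 back to 9 and 7.** The C=C bond of bridge 2 is cut into a benzylic ylide and an aldehyde. The gain is two one-ring pieces. The demand is a base that does not attack silicon.

**9 back to 8, and 7 back to 6.** The C–P bond and the O–Si bond are cut, which leads to purchasable compounds. The forward steps need nothing beyond standard quaternisation and silylation.

## Other disconnections considered

**Alternative 1:** The cut is the bond between the ring B carbon and the oxygen leading to ring C, formed oxidatively.
- Forward step: the open precursor A2 holds the ring A to ring D ether and both bridges, with ring A as its methyl ether, ring B as a 2,6-dibromophenol and ring C as a 2,6-dichlorophenol. Tl(NO3)3 should oxidise the dibromophenol by two electrons, the ring C phenol oxygen should add at a bromine-bearing ortho carbon, and zinc should then remove that bromine reductively and restore the arene to give A1. Hydrogenolysis of the three remaining halogens and cleavage of the methyl ether would lead to 17.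
- In favour: it follows the presumed biogenesis, the ring B hydroxyl is present from the start and never has to be made from nitrogen, and the ring closes near room temperature without base, so nitrobenzylic acidity plays no part. On these points it is the better plan.
- Against: four ortho halogens must be put on and three removed, three phenols must be differentiated, the electron-rich ring A can compete for the oxidant, and A2 still needs its ring A to ring D ether made by another method. Salts of trivalent thallium are acutely toxic and would be used in excess.
- Comparison: both plans close the same 18-membered ring at a diaryl ether, so the entropic problem is equal. In the chosen plan the site of bond formation is fixed by halogen and nitro group; here it depends on which phenol is oxidised and which ortho carbon is attacked. After ring closure both need two operations (equal). Before it the alternative is longer, because A2 is a linear assembly of all four rings, whereas 5 and 11 are each made in three to four steps.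

**Alternative 2:** The cut is the bond between the ring A carbon and the CH2 of bridge 1, formed by a 1,2-shift.
- Forward step: in the 17-membered spiro dienone A4 the future ether carbon of ring A is a quaternary carbon bearing the ring D oxygen and the bridge 1 CH2, and ring B is a methyl ether. BF3·OEt2 should bind the carbonyl oxygen, the CH2 should migrate to the neighbouring ring carbon, and proton loss should give the phenol A3. One demethylation would then lead to 17.
- In favour: the 18-membered ring arises by expansion of an existing ring and not by an end-to-end closure. The ring A hydroxyl appears directly and necessarily para to the ether carbon. Both neighbours of the quaternary carbon are equivalent, so there is no regiochemical question. Only one step follows the key step, one fewer than in the chosen plan.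
- Against: the difficulty moves to A4, which would need an oxidative dearomatisation of a para-alkylphenol (for example with PhI(OAc)2) with capture by the ring D phenol across a 17-membered ring, a weak nucleophile competing with solvent. Under the Lewis acid the quinol aryl ether can also ionise with loss of the ring D phenoxide instead of rearranging, and a primary alkyl group is a modest migrating group.
- Comparison: the chosen plan concentrates its risk in one substitution of well-understood mechanism; the alternative spreads it over a macrocyclic dearomatisation and a cationic rearrangement. Because all four rings must be joined linearly before A4, it is expected to be longer overall.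

**Alternative 3:** The cut is both aryl–CH bonds of bridge 2, with the two carbons delivered by the distannane A7.
- Forward step: the diiodide A6 has rings A and B as methyl ethers joined by bridge 1, with a 3-iodophenoxy group on ring A and a 4-iodophenoxy group on ring B. With Pd2(dba)3 and AsPh3 a first Stille coupling should give an aryl vinylstannane and a second, intramolecular one should close the ring as the E-stilbene A5. Hydrogenation and double demethylation would lead to 17.
- In favour: the conditions are neutral, C–C bond formation is irreversible, and no nitro or diazonium chemistry is needed. Since the two-carbon unit is symmetric, it does not matter which iodide reacts first, so there is no ordering problem; on that point it is the better plan.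
- Against: both diaryl ethers, the hard bonds of 17, must be made beforehand and in a way compatible with two aryl iodides. An E-stilbene between a para- and a meta-linked ring makes the 18-membered ring more rigid and strained than the saturated bridge. The distannane can also bridge two molecules, and organotin reagents and AsPh3 are toxic.
- Comparison: the chosen plan forms both ethers and the ring in one operation, whereas this one spends its key step on a bridge that a Wittig reaction makes easily in the open chain. After ring closure both need two operations (equal); overall the alternative is expected to be longer.

Key step: step 8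

Remark on the chemistry: 1 is bought as the benzylic bromide, which saves a radical bromination, and both Wittig products are carried on as E/Z mixtures because each double bond is saturated in the following step.

## Route

Step 1
Reactants: 1 3-fluoro-4-nitrobenzyl bromide
Product: 2 (3-fluoro-4-nitrobenzyl)triphenylphosphonium bromide
Conditions: PPh3, toluene, 60 °C
Reagents that add atoms: triphenylphosphine, c1ccc(cc1)P(c1ccccc1)c1ccccc1
Why: SN2 quaternisation of the phosphine by a benzylic bromide; the salt should precipitate from toluene, and at this temperature neither the nitro group nor the aryl fluoride reacts with PPh3.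

Step 2
Reactants: 2 (3-fluoro-4-nitrobenzyl)triphenylphosphonium bromide; 3 2-chloro-5-nitrobenzaldehyde
Product: 4 1-chloro-2-[2-(3-fluoro-4-nitrophenyl)ethenyl]-4-nitrobenzene (E/Z mixture)
Conditions: K2CO3, 18-crown-6 (cat.), CH2Cl2, rt
Reagents that add atoms: none
Why: Wittig reaction; the ylide of 2 is stabilised by the para nitro group, so a weak, non-nucleophilic base suffices and spares the fluoride of 2 and the doubly activated chloride of 3. The very electrophilic aldehyde 3 should react with this stabilised ylide at room temperature, and the alkene geometry is irrelevant.

Step 3
Reactants: 4 1-chloro-2-[2-(3-fluoro-4-nitrophenyl)ethenyl]-4-nitrobenzene (E/Z mixture)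
Product: 5 1-chloro-2-[2-(3-fluoro-4-nitrophenyl)ethyl]-4-nitrobenzene (the A-B half)
Conditions: KO2CN=NCO2K (excess, in portions), AcOH (slow addition), MeOH/THF, rt
Reagents that add atoms: none
Why: Diimide reduction; cis-diimide released from the azodicarboxylate by acetic acid transfers two hydrogens to the C=C bond in a concerted six-centre process and leaves nitro groups and aryl halides untouched. This source brings no hydrazide or sulfinate nucleophile near the fluoride ortho to nitro, and hydrogenation over palladium is excluded because it would reduce the nitro groups and the C–Cl bond.

Step 4
Reactants: 6 3-hydroxybenzaldehyde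
Product: 7 3-(triisopropylsilyloxy)benzaldehyde
Conditions: TIPSCl, imidazole, DMF, rt
Reagents that add atoms: triisopropylsilyl chloride (TIPSCl), CC(C)[Si](Cl)(C(C)C)C(C)C
Why: Silylation of a phenol with a silyl chloride under imidazole catalysis; the bulky triisopropylsilyl group is chosen so that the aryl silyl ether survives the ylide base, hydrogenation, K2CO3 and traces of fluoride until CsF is added in step 8.

Step 5
Reactants: 8 4-(benzyloxy)benzyl chloride
Product: 9 [4-(benzyloxy)benzyl]triphenylphosphonium chloride
Conditions: PPh3, toluene, reflux
Reagents that add atoms: triphenylphosphine, c1ccc(cc1)P(c1ccccc1)c1ccccc1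
Why: SN2 quaternisation of the phosphine by a benzylic chloride that is activated by the para alkoxy group.

Step 6
Reactants: 9 [4-(benzyloxy)benzyl]triphenylphosphonium chloride; 7 3-(triisopropylsilyloxy)benzaldehyde
Product: 10 {3-[2-(4-benzyloxyphenyl)ethenyl]phenoxy}triisopropylsilane (E/Z mixture)
Conditions: NaN(SiMe3)2, THF, 0 °C; then 7, 0 °C to rt
Reagents that add atoms: none
Why: Wittig reaction of a semi-stabilised benzylic ylide with an aromatic aldehyde; the amide base is non-nucleophilic and should not attack silicon, and the E/Z mixture is used as such.

Step 7
Reactants: 10 {3-[2-(4-benzyloxyphenyl)ethenyl]phenoxy}triisopropylsilane (E/Z mixture)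
Product: 11 4-{2-[3-(triisopropylsilyloxy)phenyl]ethyl}phenol (the C-D half)
Conditions: H2 (1 atm), 10% Pd/C, EtOAc, rt
Reagents that add atoms: none
Why: Heterogeneous catalytic hydrogenation; one operation should saturate the stilbene and cleave the benzyl ether by hydrogenolysis, freeing only the ring C phenol, while the aryl silyl ether is stable in a neutral aprotic solvent.

Step 8
Reactants: 5 1-chloro-2-[2-(3-fluoro-4-nitrophenyl)ethyl]-4-nitrobenzene; 11 4-{2-[3-(triisopropylsilyloxy)phenyl]ethyl}phenol
Product: 14 macrocyclic dinitro bis(diaryl ether) (17 with NO2 in place of each OH), via open-chain silyl ether 12 (not isolated), via open-chain caesium phenoxide 13 (not isolated)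
Conditions: K2CO3 (1.2 equiv), DMSO (0.1 M), rt, Ar; then dilution with degassed DMSO to about 3 mM, CsF, 100 °C
Reagents that add atoms: none
Why: Both events are addition–elimination substitutions at nitro-activated aryl halides, the standard route from phenoxides to diaryl ethers, and the second is the known variant in which fluoride unmasks an aryl silyl ether in the presence of the electrophile. In the first stage the potassium phenoxide of ring C adds to the fluorine-bearing carbon of ring B, the ortho nitro group takes up the charge of the anionic sigma complex, and fluoride leaves to give 12; this is intermolecular, should be fast at room temperature and is run concentrated. In the second stage CsF removes the silyl group from the ring D oxygen as fluorotriisopropylsilane, and phenoxide 13 adds to the chlorine-bearing carbon of ring A, para to its nitro group, and expels chloride. This attack closes the only new ring, the 18-membered one, by end-to-end C–O bond formation of an open chain, so it is run at high dilution to disfavour chain growth. No stereocenter is formed. The selectivity needed is the pairing of ring C oxygen with ring B and ring D oxygen with ring A; it is secured because only the ring C oxygen is nucleophilic in the first stage and the unhindered fluoride ortho to nitro should be far more reactive than the chloride flanked by bridge 1, while the bulky silyl ether should resist K2CO3 and the poorly soluble KF until CsF is added. DMSO is preferred to DMF for the hot stage so that no dimethylamine can form and take the chloride, and air is excluded because the ring B benzylic CH2 para to nitro is acidic.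

Step 9
Reactants: 14 macrocyclic dinitro bis(diaryl ether)
Product: 15 macrocyclic dianiline (17 with NH2 in place of each OH)
Conditions: H2 (1 atm), 10% Pd/C, EtOAc/EtOH, rt
Reagents that add atoms: none
Why: Catalytic hydrogenation of aromatic nitro groups to anilines; the molecule now holds no halogen, alkene or benzyl ether, and diaryl ethers are inert. The electron-rich dianiline is used at once.

Step 10
Reactants: 15 macrocyclic dianiline
Product: 17 dihydroptychantol A, via bis(diazonium) hydrogensulfate 16 (not isolated)
Conditions: NaNO2 (2.1 equiv), H2SO4, AcOH/H2O, 0 °C; then Cu(NO3)2 (large excess), Cu2O (substoichiometric, in portions), H2O, rt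
Reagents that add atoms: water, O
Why: Diazotisation followed by a Sandmeyer-type hydroxylation; monovalent copper reduces each diazonium group to an aryl radical with loss of N2, divalent copper in large excess captures the radical, and the aryl copper species gives the phenol with water as oxygen source while monovalent copper is regenerated. The reaction runs at room temperature in acid, so the diazonium salt is neither isolated nor heated and azo coupling with the phenol formed should be slow; the high concentration of divalent copper is what should outrun attack of the ring B radical on ring C.

## Compound list

1 | 3-fluoro-4-nitrobenzyl bromide (4-(bromomethyl)-2-fluoro-1-nitrobenzene) | BrCc1ccc([N+](=O)[O-])c(F)c1 | starting material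
2 | (3-fluoro-4-nitrobenzyl)triphenylphosphonium bromide | [Br-].[O-][N+](=O)c1ccc(C[P+](c2ccccc2)(c2ccccc2)c2ccccc2)cc1F | intermediate
3 | 2-chloro-5-nitrobenzaldehyde | O=Cc1cc([N+](=O)[O-])ccc1Cl | starting material
4 | 1-chloro-2-[2-(3-fluoro-4-nitrophenyl)ethenyl]-4-nitrobenzene, E/Z mixture | [O-][N+](=O)c1ccc(Cl)c(c1)C=Cc1ccc([N+](=O)[O-])c(F)c1 | intermediate
5 | 1-chloro-2-[2-(3-fluoro-4-nitrophenyl)ethyl]-4-nitrobenzene (A-B half) | [O-][N+](=O)c1ccc(Cl)c(c1)CCc1ccc([N+](=O)[O-])c(F)c1 | intermediate
6 | 3-hydroxybenzaldehyde | O=Cc1cccc(O)c1 | starting material
7 | 3-(triisopropylsilyloxy)benzaldehyde | O=Cc1cccc(O[Si](C(C)C)(C(C)C)C(C)C)c1 | intermediate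
8 | 4-(benzyloxy)benzyl chloride | ClCc1ccc(OCc2ccccc2)cc1 | starting material
9 | [4-(benzyloxy)benzyl]triphenylphosphonium chloride | [Cl-].c1ccc(cc1)COc1ccc(C[P+](c2ccccc2)(c2ccccc2)c2ccccc2)cc1 | intermediate
10 | {3-[2-(4-benzyloxyphenyl)ethenyl]phenoxy}triisopropylsilane, E/Z mixture | CC(C)[Si](Oc1cccc(C=Cc2ccc(OCc3ccccc3)cc2)c1)(C(C)C)C(C)C | intermediate
11 | 4-{2-[3-(triisopropylsilyloxy)phenyl]ethyl}phenol (C-D half) | Oc1ccc(cc1)CCc1cccc(O[Si](C(C)C)(C(C)C)C(C)C)c1 | intermediate
12 | open-chain silyl ether: 1-chloro-4-nitro-2-{2-[4-nitro-3-(4-{2-[3-(triisopropylsilyloxy)phenyl]ethyl}phenoxy)phenyl]ethyl}benzene | [O-][N+](=O)c1ccc(Cl)c(c1)CCc1ccc([N+](=O)[O-])c(c1)Oc1ccc(cc1)CCc1cccc(O[Si](C(C)C)(C(C)C)C(C)C)c1 | intermediate (not isolated)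
13 | open-chain caesium phenoxide: caesium salt of the ring D phenol obtained from 12 by loss of the silyl group | [Cs+].[O-][N+](=O)c1ccc(Cl)c(c1)CCc1ccc([N+](=O)[O-])c(c1)Oc1ccc(cc1)CCc1cccc([O-])c1 | intermediate (not isolated)
14 | macrocyclic dinitro bis(diaryl ether): 18-membered ring of 17 with NO2 on ring A para to its ether oxygen and NO2 on ring B ortho to its ether oxygen | [O-][N+](=O)c1ccc2c(c1)CCc1ccc([N+](=O)[O-])c(c1)Oc1ccc(cc1)CCc1cccc(c1)O2 | intermediate
15 | macrocyclic dianiline: as 14 with NH2 in place of each NO2 | Nc1ccc2c(c1)CCc1ccc(N)c(c1)Oc1ccc(cc1)CCc1cccc(c1)O2 | intermediate
16 | macrocyclic bis(diazonium) bis(hydrogensulfate) | N#[N+]c1ccc2c(c1)CCc1ccc([N+]#N)c(c1)Oc1ccc(cc1)CCc1cccc(c1)O2.OS(=O)(=O)[O-].OS(=O)(=O)[O-] | intermediate (not isolated)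
17 | dihydroptychantol A | Oc1ccc2c(c1)CCc1ccc(O)c(c1)Oc1ccc(cc1)CCc1cccc(c1)O2 | target

## Step count and least certain steps

Total: 10 steps. Longest linear sequence: 6 steps (steps 1, 2, 3, 8, 9, 10; the branch through steps 4, 6, 7, 8, 9, 10 is equally long).

**Step 8 (key step).**
- Most likely failure: slow ring closure at the hindered chloride, so that chain growth between molecules, ether exchange at the ring B carbon or base-induced decay at the nitrobenzylic CH2 takes over. A second risk is early loss of the silyl group through the fluoride released in the first stage, which would scramble the pairing.
- Fallback: the two ethers are made in separate operations and the ring is closed at a fluoride, so pairing is set by the order of assembly and not by halogen discrimination. The fallback sets out from 11. Substitution of 3-fluoro-4-nitrobenzaldehyde (O=Cc1ccc([N+](=O)[O-])c(F)c1) by the ring C phenoxide (K2CO3, DMF, rt) should give the silyl ether aldehyde F1. A Wittig reaction of F1 with (2-fluoro-5-nitrobenzyl)triphenylphosphonium bromide F2, made from 2-fluoro-5-nitrobenzyl bromide (BrCc1cc([N+](=O)[O-])ccc1F) and PPh3 and used with K2CO3 and 18-crown-6 in CH2Cl2, should give the fluoro stilbene F3. Diimide reduction as in step 3 should give the fluoro bibenzyl F4. CsF in dilute DMSO at 40–60 °C should then unmask the ring D phenoxide and close the ring at the fluoride para to nitro, which returns to the route at 14.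

**Step 10.**
- Most likely failure: incomplete diazotisation of a poorly soluble bis-ammonium salt, azo coupling of diazonium ion with phenol already formed, ring closure of the ring B aryl radical onto ring C, or hydrogen abstraction by the radical.
- Fallback: this sets out from 15. One-pot diazotisation and iodination in an organic medium (NaNO2, p-TsOH, KI, MeCN, rt) should give the macrocyclic diiodide F5, with no phenol present while diazonium ions exist. Hydroxylation catalysed by zerovalent palladium (Pd2(dba)3, 2-di-tert-butylphosphino-2',4',6'-triisopropylbiphenyl, KOH, dioxane/H2O, 100 °C, Ar) then returns to the route at 17.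

**Step 3.**
- Most likely failure: incomplete saturation, because diimide disproportionates faster than it transfers hydrogen to an ortho-substituted, electron-poor stilbene, so that alkene remains after several charges.
- Fallback: this sets out from 4 and replaces reagent-based hydrogen transfer by homogeneous catalytic hydrogenation (H2, 4 atm, RhCl(PPh3)3, toluene/EtOH, 50 °C), which does not reduce nitro groups or aryl halides. It returns to the route at 5 and makes no new compound (F0).

**Step 2.**
- Most likely failure: sluggish olefination by the stabilised ylide, so that substitution of the doubly activated chloride of 3 or of the fluoride by carbonate or adventitious water, or arylation of the ylide carbon, competes.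
- Fallback: the stilbene is made by a Heck reaction instead. It sets out from 3. Methylenation (Ph3PCH3Br, NaN(SiMe3)2, THF, −78 °C) should give 1-chloro-2-ethenyl-4-nitrobenzene F6. Coupling of F6 with 4-bromo-2-fluoro-1-nitrobenzene (Brc1ccc([N+](=O)[O-])c(F)c1; Pd(OAc)2, P(o-tol)3, Et3N, MeCN, 80 °C) should occur at the C–Br bond only and returns to the route at 4 as its E isomer.

## Further compounds

F1 | step 8 | 4-nitro-3-(4-{2-[3-(triisopropylsilyloxy)phenyl]ethyl}phenoxy)benzaldehyde | O=Cc1ccc([N+](=O)[O-])c(c1)Oc1ccc(cc1)CCc1cccc(O[Si](C(C)C)(C(C)C)C(C)C)c1
F2 | step 8 | (2-fluoro-5-nitrobenzyl)triphenylphosphonium bromide | [Br-].[O-][N+](=O)c1ccc(F)c(c1)C[P+](c1ccccc1)(c1ccccc1)c1ccccc1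
F3 | step 8 | 1-fluoro-4-nitro-2-{2-[4-nitro-3-(4-{2-[3-(triisopropylsilyloxy)phenyl]ethyl}phenoxy)phenyl]ethenyl}benzene, E/Z mixture | [O-][N+](=O)c1ccc(F)c(c1)C=Cc1ccc([N+](=O)[O-])c(c1)Oc1ccc(cc1)CCc1cccc(O[Si](C(C)C)(C(C)C)C(C)C)c1
F4 | step 8 | 1-fluoro-4-nitro-2-{2-[4-nitro-3-(4-{2-[3-(triisopropylsilyloxy)phenyl]ethyl}phenoxy)phenyl]ethyl}benzene (fluoro analogue of 12) | [O-][N+](=O)c1ccc(F)c(c1)CCc1ccc([N+](=O)[O-])c(c1)Oc1ccc(cc1)CCc1cccc(O[Si](C(C)C)(C(C)C)C(C)C)c1
F5 | step 10 | macrocyclic diiodide (17 with I in place of each OH) | Ic1ccc2c(c1)CCc1ccc(I)c(c1)Oc1ccc(cc1)CCc1cccc(c1)O2
F0 | step 3 | none | none
F6 | step 2 | 1-chloro-2-ethenyl-4-nitrobenzene | C=Cc1cc(ccc1Cl)[N+](=O)[O-]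
A1 | alternative 1 | macrocyclic bromo dichloro diaryl ether, ring A methyl ether | COc1ccc2c(c1)CCc1cc(Br)c(O)c(c1)Oc1c(Cl)cc(cc1Cl)CCc1cccc(c1)O2
A2 | alternative 1 | open precursor with 2,6-dibromophenol (ring B) and 2,6-dichlorophenol (ring C), ring A methyl ether | COc1ccc(Oc2cccc(CCc3cc(Cl)c(O)c(Cl)c3)c2)c(c1)CCc1cc(Br)c(O)c(Br)c1
A3 | alternative 2 | dihydroptychantol A ring B monomethyl ether | Oc1ccc2c(c1)CCc1ccc(OC)c(c1)Oc1ccc(cc1)CCc1cccc(c1)O2
A4 | alternative 2 | 17-membered spiro quinol ether (4-alkyl-4-aryloxycyclohexa-2,5-dienone) | O=C1C=CC2(C=C1)CCc1ccc(OC)c(c1)Oc1ccc(cc1)CCc1cccc(c1)O2
A5 | alternative 3 | macrocyclic E-stilbene at bridge 2, dimethyl ether | COc1ccc2c(c1)CCc1ccc(OC)c(c1)Oc1ccc(cc1)/C=C/c1cccc(c1)O2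
A6 | alternative 3 | open diiodide: bridge 1 bibenzyl dimethyl ether with 3-iodophenoxy on ring A and 4-iodophenoxy on ring B | COc1ccc(Oc2cccc(I)c2)c(c1)CCc1ccc(OC)c(Oc2ccc(I)cc2)c1
A7 | alternative 3 | (E)-1,2-bis(tributylstannyl)ethene | CCCC[Sn](CCCC)(CCCC)/C=C/[Sn](CCCC)(CCCC)CCCC
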